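## Retrosynthetic overview

1. The enone side chain is made last: oxidation of a secondary allylic alcohol that comes from an (E)-alkenylzinc adding to an α,α-disubstituted epoxy aldehyde. That oxirane comes from Sharpless epoxidation of a 2-substituted allyl alcohol.
2. The ring oxirane comes from hydroxyl-directed epoxidation after 1,2-reduction of an α'-acyloxy cyclohexenone, followed by re-oxidation. The isovalerate is placed on the acyloin hydroxyl of that enone.
3. The cyclohexenone arises by 5 → 6 ring enlargement of a 1-hydroxycyclopent-2-ene-1-carbaldehyde through α-ketol (acyloin) shifts. The enabling feature is the O–CH–C(=O) unit of the carbocycle (ester-bearing CH next to the ring ketone), whose ketone is flanked on the other side by the C(CH3)–CH oxirane carbons, a masked enone. A conjugated acyloin of this kind is the thermodynamic end point of 1,2-shifts from a tertiary α-hydroxy aldehyde.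
4. The cyclopentene aldehyde comes from (R)-limonene (oxygenation of the isopropenyl methyl, ozonolysis of the ring alkene, aldol condensation). Limonene supplies the side-chain-bearing ring stereocentre.
5. Ring order: cyclopentene (step 4) → cyclohexenone by ring expansion (step 7) → ring oxirane (step 10) → side-chain oxirane (step 13).

Key step: step 7

Remark: 2-methyl-2-(trimethylsilyloxy)but-3-yne and 3-methylbutanoyl chloride are taken as purchasable; the silyl ether is otherwise one silylation from 2-methylbut-3-yn-2-ol.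

## Route

Step 1
Reactants: 1 (R)-(+)-limonene
Product: 4 (R)-p-mentha-1,8-dien-10-ol, via allyllithium 2 (not isolated), via dimethyl allylboronate 3 (not isolated)
Conditions: n-BuLi, TMEDA, hexane, rt; B(OMe)3, Et2O, −78 °C → rt; H2O2, aq NaOH, 0 °C
Reagents that add atoms: hydrogen peroxide OO (hydroxyl O of 4); n-butyllithium [Li]CCCC (Li of 2); trimethyl borate COB(OC)OC (B(OMe)2 of 3)
Why: Allylic metalation with n-BuLi·TMEDA should deprotonate only the isopropenyl methyl group, and borylation then organoborane oxidation convert the 2-substituted allyl anion into the primary allylic alcohol without touching the ring stereocentre.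

Step 2
Reactants: 4 (R)-p-mentha-1,8-dien-10-ol
Product: 5 tert-butyldimethylsilyl ether of 4
Conditions: TBSCl, imidazole, DMF, rt
Reagents that add atoms: tert-butyldimethylsilyl chloride CC(C)(C)[Si](C)(C)Cl
Why: Standard silyl protection of a primary alcohol gives an ether that should survive ozone, amine, alkoxide, Lewis acid and hydride.

Step 3
Reactants: 5 tert-butyldimethylsilyl ether of 4
Product: 7 (3R)-3-[3-(tert-butyldimethylsilyloxy)prop-1-en-2-yl]-6-oxoheptanal, via secondary ozonide 6 (not isolated)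
Conditions: O3 (1 equiv, indicator end point), CH2Cl2, −78 °C; Me2S, −78 °C → rt
Reagents that add atoms: ozone [O-][O+]=O
Why: Ozonolysis with reductive work-up should cleave the electron-rich trisubstituted ring alkene in preference to the 1,1-disubstituted alkene, which is deactivated by the allylic silyl ether.

Step 4
Reactants: 7 (3R)-3-[3-(tert-butyldimethylsilyloxy)prop-1-en-2-yl]-6-oxoheptanal
Product: 9 (5S)-2-methyl-5-[3-(tert-butyldimethylsilyloxy)prop-1-en-2-yl]cyclopent-1-ene-1-carbaldehyde, via β-hydroxy aldehyde 8 (not isolated)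
Conditions: piperidine (cat.), AcOH (cat.), benzene, reflux, Dean–Stark
Reagents that add atoms: none
Why: Amine-catalysed intramolecular aldol condensation (aldehyde α-carbon onto the methyl ketone, five-membered ring) and dehydration should give the conjugated cyclopentene aldehyde; the stereocentre is not enolisable.

Step 5
Reactants: 9 (5S)-2-methyl-5-[3-(tert-butyldimethylsilyloxy)prop-1-en-2-yl]cyclopent-1-ene-1-carbaldehyde
Product: 10 trimethylsilyl dienol ether of 9 (1-[(trimethylsilyloxy)methylidene]-2-methylcyclopent-2-ene, side chain at C5, E/Z mixture)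
Conditions: TMSOTf, Et3N, Et2O, 0 °C
Reagents that add atoms: trimethylsilyl trifluoromethanesulfonate C[Si](C)(C)OS(=O)(=O)C(F)(F)F
Why: Soft enolisation of the enal through its O-silyl allyl cation should remove a ring γ-proton and give the more substituted cross-ring 1-siloxy diene (silyl dienol ether formation).

Step 6
Reactants: 10 trimethylsilyl dienol ether of 9
Product: 12 (1S,5S)-1-hydroxy-2-methyl-5-[3-(tert-butyldimethylsilyloxy)prop-1-en-2-yl]cyclopent-2-ene-1-carbaldehyde (OH trans to the side chain), via potassium dienolate 11 (not isolated)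
Conditions: t-BuOK, THF, −78 °C; 2-(phenylsulfonyl)-3-phenyloxaziridine, −78 °C; AcOH quench
Reagents that add atoms: 2-(phenylsulfonyl)-3-phenyloxaziridine O=S(=O)(c1ccccc1)N1OC1c1ccccc1 (hydroxyl O of 12); potassium tert-butoxide CC(C)(C)O[K] (K of 11)
Why: Alkoxide cleavage of the silyl enol ether should give the regiodefined potassium dienolate, and N-sulfonyloxaziridine enolate hydroxylation (Davis oxidation) at the α-carbon anti to the neighbouring side chain sets the tertiary carbinol trans to it and leaves the alkene in the ring.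

Step 7
Reactants: 12 (1S,5S)-1-hydroxy-2-methyl-5-[3-(tert-butyldimethylsilyloxy)prop-1-en-2-yl]cyclopent-2-ene-1-carbaldehyde
Product: 14 (5S,6S)-6-hydroxy-2-methyl-5-[3-(tert-butyldimethylsilyloxy)prop-1-en-2-yl]cyclohex-2-en-1-one, via β,γ-unsaturated ketol 13 (not isolated)
Conditions: Sc(OTf)3 (10 mol %), 4 Å MS, PhMe, 0 → 45 °C
Reagents that add atoms: none
Why: Sc(III) should chelate the carbinol and formyl oxygens in a syn-periplanar five-membered chelate, and a ring carbon then migrates suprafacially from the carbinol carbon to the formyl carbon (α-ketol/acyloin rearrangement), as in Lewis-acid ring enlargements of 1-hydroxycycloalkanecarbaldehydes and the D-homoannulation of 17-hydroxy-20-keto steroids. The six-membered ring is closed by this 1,2-shift, which inserts the exocyclic formyl carbon into the cyclopentene (ring enlargement by one carbon, not a cyclisation), driven by the aldehyde-to-ketone change. The alkenyl ring carbon is expected to shift first to give ketol 13, in which a second chelate-bound 1,2-hydride shift (ketol transposition) moves the carbonyl into conjugation with the ring alkene; direct shift of the sp3 ring carbon gives 14 in one event, so both migration modes should end in the same conjugated acyloin. The new CH–OH stereocentre is controlled by the chelate, because each suprafacial shift places the new hydroxyl on the face that carried the previous carbinol oxygen, so the trans carbinol of 12 is relayed to the trans (diequatorial, also more stable) hydroxy enone. The selectivity needed is conjugated over transposed ketol with retention at the side-chain-bearing carbon; the ring alkene next to the carbinol carbon secures the first (only 14 is an enone), and a migrating carbon keeps its configuration in a 1,2-shift.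

Step 8
Reactants: 14 (5S,6S)-6-hydroxy-2-methyl-5-[3-(tert-butyldimethylsilyloxy)prop-1-en-2-yl]cyclohex-2-en-1-one; 15 3-methylbutanoyl chloride
Product: 16 (1S,6S)-3-methyl-2-oxo-6-[3-(tert-butyldimethylsilyloxy)prop-1-en-2-yl]cyclohex-3-en-1-yl 3-methylbutanoate
Conditions: pyridine, DMAP (cat.), CH2Cl2, 0 °C
Reagents that add atoms: none
Why: DMAP-catalysed O-acylation of the secondary acyloin hydroxyl should install the isovalerate without touching the C–H stereocentre and blocks further ketol tautomerism.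

Step 9
Reactants: 16 (1S,6S)-3-methyl-2-oxo-6-[3-(tert-butyldimethylsilyloxy)prop-1-en-2-yl]cyclohex-3-en-1-yl 3-methylbutanoate
Product: 17 (1S,2S,6S)-2-hydroxy-3-methyl-6-[3-(tert-butyldimethylsilyloxy)prop-1-en-2-yl]cyclohex-3-en-1-yl 3-methylbutanoate
Conditions: NaBH4, CeCl3·7H2O, MeOH, −78 °C
Reagents that add atoms: none
Why: Luche 1,2-reduction should deliver hydride axially, anti to the axial C–H of the ester-bearing carbon, giving the pseudo-equatorial allylic alcohol trans to the ester and cis to the side chain (the sense of carvone → cis-carveol).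

Step 10
Reactants: 17 (1S,2S,6S)-2-hydroxy-3-methyl-6-[3-(tert-butyldimethylsilyloxy)prop-1-en-2-yl]cyclohex-3-en-1-yl 3-methylbutanoate
Product: 18 (1R,2R,3S,4S,6S)-2-hydroxy-1-methyl-4-[3-(tert-butyldimethylsilyloxy)prop-1-en-2-yl]-7-oxabicyclo[4.1.0]heptan-3-yl 3-methylbutanoate
Conditions: VO(acac)2 (5 mol %), t-BuOOH (decane), CH2Cl2, 0 °C → rt
Reagents that add atoms: tert-butyl hydroperoxide CC(C)(C)OO
Why: Vanadium-catalysed hydroxyl-directed epoxidation should deliver oxygen to the trisubstituted ring alkene syn to the allylic OH (cis to the side chain, trans to the ester) and leave the undirected 1,1-disubstituted alkene alone.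

Step 11
Reactants: 18 (1R,2R,3S,4S,6S)-2-hydroxy-1-methyl-4-[3-(tert-butyldimethylsilyloxy)prop-1-en-2-yl]-7-oxabicyclo[4.1.0]heptan-3-yl 3-methylbutanoate
Product: 19 (1S,3S,4S,6S)-1-methyl-2-oxo-4-[3-(tert-butyldimethylsilyloxy)prop-1-en-2-yl]-7-oxabicyclo[4.1.0]heptan-3-yl 3-methylbutanoate
Conditions: Dess–Martin periodinane, NaHCO3, CH2Cl2, rt
Reagents that add atoms: none
Why: Buffered Dess–Martin oxidation of the secondary epoxy alcohol should give the α,β-epoxy ketone without epimerising the adjacent ester-bearing carbon.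

Step 12
Reactants: 19 (1S,3S,4S,6S)-1-methyl-2-oxo-4-[3-(tert-butyldimethylsilyloxy)prop-1-en-2-yl]-7-oxabicyclo[4.1.0]heptan-3-yl 3-methylbutanoate
Product: 20 (1S,3S,4S,6S)-4-(3-hydroxyprop-1-en-2-yl)-1-methyl-2-oxo-7-oxabicyclo[4.1.0]heptan-3-yl 3-methylbutanoate
Conditions: HF·pyridine, pyridine, THF, 0 °C → rt
Reagents that add atoms: none
Why: Buffered fluoride desilylation of the primary allylic silyl ether should be tolerated by the epoxy ketone and the ester.

Step 13
Reactants: 20 (1S,3S,4S,6S)-4-(3-hydroxyprop-1-en-2-yl)-1-methyl-2-oxo-7-oxabicyclo[4.1.0]heptan-3-yl 3-methylbutanoate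
Product: 21 (1S,3S,4R,6S)-4-[(2S)-2-(hydroxymethyl)oxiran-2-yl]-1-methyl-2-oxo-7-oxabicyclo[4.1.0]heptan-3-yl 3-methylbutanoate
Conditions: Ti(OiPr)4 (10 mol %), L-(+)-DIPT (12 mol %), t-BuOOH, 4 Å MS, CH2Cl2, −20 °C
Reagents that add atoms: tert-butyl hydroperoxide CC(C)(C)OO
Why: Sharpless asymmetric epoxidation of the 2-substituted allyl alcohol under reagent control (L-(+)-tartrate gives the (S)-2,2-disubstituted epoxy alcohol, as with 2-methylallyl alcohol) should set the quaternary oxirane centre.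

Step 14
Reactants: 21 (1S,3S,4R,6S)-4-[(2S)-2-(hydroxymethyl)oxiran-2-yl]-1-methyl-2-oxo-7-oxabicyclo[4.1.0]heptan-3-yl 3-methylbutanoate
Product: 22 (1S,3S,4R,6S)-4-[(2R)-2-formyloxiran-2-yl]-1-methyl-2-oxo-7-oxabicyclo[4.1.0]heptan-3-yl 3-methylbutanoate
Conditions: Dess–Martin periodinane, NaHCO3, CH2Cl2, 0 °C → rt
Reagents that add atoms: none
Why: Dess–Martin oxidation of the primary epoxy alcohol should give an epoxy aldehyde that has no α-hydrogen and cannot epimerise.

Step 15
Reactants: 22 (1S,3S,4R,6S)-4-[(2R)-2-formyloxiran-2-yl]-1-methyl-2-oxo-7-oxabicyclo[4.1.0]heptan-3-yl 3-methylbutanoate; 23 2-methyl-2-(trimethylsilyloxy)but-3-yne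
Product: 27 (1S,3S,4R,6S)-4-{(2R)-2-[(2E)-1,4-dihydroxy-4-methylpent-2-en-1-yl]oxiran-2-yl}-1-methyl-2-oxo-7-oxabicyclo[4.1.0]heptan-3-yl 3-methylbutanoate (both carbinol epimers), via alkenylzirconocene 24 (not isolated), via alkenyl(methyl)zinc 25 (not isolated), via trimethylsilyl ether adduct 26 (not isolated)
Conditions: 23, Cp2Zr(H)Cl, CH2Cl2, rt; Me2Zn, PhMe, −65 °C; 22, 0 °C; aq NH4Cl; citric acid, MeOH, 0 °C
Reagents that add atoms: zirconocene chloride hydride [H][Zr](Cl)(C1C=CC=C1)C1C=CC=C1 (Cp2ZrCl of 24); dimethylzinc C[Zn]C (MeZn of 25)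
Why: syn-Hydrozirconation of the terminal alkyne, Zr→Zn transmetalation and 1,2-addition of the (E)-alkenylzinc should be selective for the aldehyde over the hindered ring ketone and the ester; the new carbinol configuration is irrelevant because it is oxidised next, and mild acidic methanolysis removes the tertiary silyl ether.

Step 16
Reactants: 27 (1S,3S,4R,6S)-4-{(2R)-2-[(2E)-1,4-dihydroxy-4-methylpent-2-en-1-yl]oxiran-2-yl}-1-methyl-2-oxo-7-oxabicyclo[4.1.0]heptan-3-yl 3-methylbutanoate
Product: 28 (1S,3S,4R,6S)-4-{(2R)-2-[(2E)-4-hydroxy-4-methylpent-2-enoyl]oxiran-2-yl}-1-methyl-2-oxo-7-oxabicyclo[4.1.0]heptan-3-yl 3-methylbutanoate (CNP0292003.1)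
Conditions: Dess–Martin periodinane, NaHCO3, CH2Cl2, 0 °C
Reagents that add atoms: none
Why: Dess–Martin oxidation of the secondary allylic alcohol should give the (E)-enone from both carbinol epimers while the tertiary alcohol stays untouched.

## Compound list

1 | (R)-(+)-limonene | CC1=CC[C@@H](CC1)C(C)=C | starting material
2 | 2-[(1R)-4-methylcyclohex-3-en-1-yl]allyllithium | [Li]CC(=C)[C@@H]1CCC(C)=CC1 | intermediate
3 | dimethyl {2-[(1R)-4-methylcyclohex-3-en-1-yl]prop-2-en-1-yl}boronate | COB(OC)CC(=C)[C@@H]1CCC(C)=CC1 | intermediate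
4 | 2-[(1R)-4-methylcyclohex-3-en-1-yl]prop-2-en-1-ol ((R)-p-mentha-1,8-dien-10-ol) | OCC(=C)[C@@H]1CCC(C)=CC1 | intermediate
5 | tert-butyldimethylsilyl ether of 4 | CC(C)(C)[Si](C)(C)OCC(=C)[C@@H]1CCC(C)=CC1 | intermediate
6 | secondary ozonide (1,2,4-trioxolane) of the ring alkene of 5, diastereomer mixture | CC12CC[C@H](CC(O1)OO2)C(=C)CO[Si](C)(C)C(C)(C)C | intermediate
7 | (3R)-3-[3-(tert-butyldimethylsilyloxy)prop-1-en-2-yl]-6-oxoheptanal | CC(=O)CC[C@H](CC=O)C(=C)CO[Si](C)(C)C(C)(C)C | intermediate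
8 | 2-hydroxy-2-methyl-5-[3-(tert-butyldimethylsilyloxy)prop-1-en-2-yl]cyclopentane-1-carbaldehyde (aldol adduct, mixture) | O=CC1C(C)(O)CC[C@H]1C(=C)CO[Si](C)(C)C(C)(C)C | intermediate
9 | (5S)-2-methyl-5-[3-(tert-butyldimethylsilyloxy)prop-1-en-2-yl]cyclopent-1-ene-1-carbaldehyde | O=CC1=C(C)CC[C@H]1C(=C)CO[Si](C)(C)C(C)(C)C | intermediate
10 | trimethylsilyl dienol ether of 9 (E/Z mixture) | C[Si](C)(C)OC=C1C(C)=CC[C@H]1C(=C)CO[Si](C)(C)C(C)(C)C | intermediate
11 | potassium dienolate of 9 | [K+].[O-]C=C1C(C)=CC[C@H]1C(=C)CO[Si](C)(C)C(C)(C)C | intermediate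
12 | (1S,5S)-1-hydroxy-2-methyl-5-[3-(tert-butyldimethylsilyloxy)prop-1-en-2-yl]cyclopent-2-ene-1-carbaldehyde | O=C[C@@]1(O)C(C)=CC[C@H]1C(=C)CO[Si](C)(C)C(C)(C)C | intermediate
13 | (2R,6S)-2-hydroxy-3-methyl-6-[3-(tert-butyldimethylsilyloxy)prop-1-en-2-yl]cyclohex-3-en-1-one | O=C1[C@H](O)C(C)=CC[C@H]1C(=C)CO[Si](C)(C)C(C)(C)C | intermediate
14 | (5S,6S)-6-hydroxy-2-methyl-5-[3-(tert-butyldimethylsilyloxy)prop-1-en-2-yl]cyclohex-2-en-1-one | O=C1C(C)=CC[C@@H](C(=C)CO[Si](C)(C)C(C)(C)C)[C@@H]1O | intermediate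
15 | 3-methylbutanoyl chloride | CC(C)CC(Cl)=O | starting material
16 | (1S,6S)-3-methyl-2-oxo-6-[3-(tert-butyldimethylsilyloxy)prop-1-en-2-yl]cyclohex-3-en-1-yl 3-methylbutanoate | O=C1C(C)=CC[C@@H](C(=C)CO[Si](C)(C)C(C)(C)C)[C@@H]1OC(=O)CC(C)C | intermediate
17 | (1S,2S,6S)-2-hydroxy-3-methyl-6-[3-(tert-butyldimethylsilyloxy)prop-1-en-2-yl]cyclohex-3-en-1-yl 3-methylbutanoate | O[C@H]1C(C)=CC[C@@H](C(=C)CO[Si](C)(C)C(C)(C)C)[C@@H]1OC(=O)CC(C)C | intermediate
18 | (1R,2R,3S,4S,6S)-2-hydroxy-1-methyl-4-[3-(tert-butyldimethylsilyloxy)prop-1-en-2-yl]-7-oxabicyclo[4.1.0]heptan-3-yl 3-methylbutanoate | O[C@H]1[C@@]2(C)O[C@H]2C[C@@H](C(=C)CO[Si](C)(C)C(C)(C)C)[C@@H]1OC(=O)CC(C)C | intermediate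
19 | (1S,3S,4S,6S)-1-methyl-2-oxo-4-[3-(tert-butyldimethylsilyloxy)prop-1-en-2-yl]-7-oxabicyclo[4.1.0]heptan-3-yl 3-methylbutanoate | O=C1[C@@]2(C)O[C@H]2C[C@@H](C(=C)CO[Si](C)(C)C(C)(C)C)[C@@H]1OC(=O)CC(C)C | intermediate
20 | (1S,3S,4S,6S)-4-(3-hydroxyprop-1-en-2-yl)-1-methyl-2-oxo-7-oxabicyclo[4.1.0]heptan-3-yl 3-methylbutanoate | O=C1[C@@]2(C)O[C@H]2C[C@@H](C(=C)CO)[C@@H]1OC(=O)CC(C)C | intermediate
21 | (1S,3S,4R,6S)-4-[(2S)-2-(hydroxymethyl)oxiran-2-yl]-1-methyl-2-oxo-7-oxabicyclo[4.1.0]heptan-3-yl 3-methylbutanoate | O=C1[C@@]2(C)O[C@H]2C[C@@H]([C@]3(CO)CO3)[C@@H]1OC(=O)CC(C)C | intermediate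
22 | (1S,3S,4R,6S)-4-[(2R)-2-formyloxiran-2-yl]-1-methyl-2-oxo-7-oxabicyclo[4.1.0]heptan-3-yl 3-methylbutanoate | O=C1[C@@]2(C)O[C@H]2C[C@@H]([C@]3(C=O)CO3)[C@@H]1OC(=O)CC(C)C | intermediate
23 | 2-methyl-2-(trimethylsilyloxy)but-3-yne | C#CC(C)(C)O[Si](C)(C)C | starting material
24 | chloro[(E)-3-methyl-3-(trimethylsilyloxy)but-1-enyl]zirconocene | C[Si](C)(C)OC(C)(C)/C=C/[Zr](Cl)(C1C=CC=C1)C1C=CC=C1 | intermediate
25 | methyl[(E)-3-methyl-3-(trimethylsilyloxy)but-1-enyl]zinc | C[Zn]/C=C/C(C)(C)O[Si](C)(C)C | intermediate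
26 | trimethylsilyl ether of 27 at the tertiary hydroxyl (carbinol epimers) | O=C1[C@@]2(C)O[C@H]2C[C@@H]([C@]3(C(O)/C=C/C(C)(C)O[Si](C)(C)C)CO3)[C@@H]1OC(=O)CC(C)C | intermediate
27 | (1S,3S,4R,6S)-4-{(2R)-2-[(2E)-1,4-dihydroxy-4-methylpent-2-en-1-yl]oxiran-2-yl}-1-methyl-2-oxo-7-oxabicyclo[4.1.0]heptan-3-yl 3-methylbutanoate (carbinol epimers) | O=C1[C@@]2(C)O[C@H]2C[C@@H]([C@]3(C(O)/C=C/C(C)(C)O)CO3)[C@@H]1OC(=O)CC(C)C | intermediate
28 | (1S,3S,4R,6S)-4-{(2R)-2-[(2E)-4-hydroxy-4-methylpent-2-enoyl]oxiran-2-yl}-1-methyl-2-oxo-7-oxabicyclo[4.1.0]heptan-3-yl 3-methylbutanoate | CC(C)CC(=O)O[C@@H]1C(=O)[C@@]2(C)O[C@H]2C[C@H]1[C@]1(C(=O)/C=C/C(C)(C)O)CO1 | target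

## Count and risks

Total step count: 16. Longest linear sequence: 16 steps from (R)-limonene (15 and 23 are bought).

**Step 7 (ring-enlarging acyloin shifts).** The process may stall at the transposed ketol after the alkenyl shift. The ketol may also enolise under the Lewis acid, either toward the side-chain-bearing carbon (erosion of configuration) or on to the diosphenol, and the silyl ether may be lost.
Fallback: the carbonyl is transposed by redox instead of by the hydride shift. The scandium reaction is stopped at 0 °C and the route sets out from the kinetic ketol 13, now isolated. Luche reduction (NaBH4, CeCl3, MeOH, −78 °C; axial hydride delivery) should give the cis-3-methyl-6-[3-(tert-butyldimethylsilyloxy)prop-1-en-2-yl]cyclohex-3-ene-1,2-diol F1, with both hydroxyls trans to the side chain. MnO2 (CH2Cl2, rt) should then oxidise only the allylic carbinol, and the route comes back at hydroxy enone 14 without any enolisable intermediate.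

**Step 6 (dienolate hydroxylation).** Oxygen transfer may occur at the γ-carbon instead of the α-carbon. The dienolate may equilibrate to the exocyclic isomer, or it may add to the aldehyde or to the sulfonimine by-product.
Fallback: γ-reactivity is used instead of fought. Setting out from silyl dienol ether 10, PhSeCl (CH2Cl2, −78 °C) should selenenylate the vinylogous γ-carbon anti to the side chain to give 2-methyl-3-(phenylselanyl)-5-[3-(tert-butyldimethylsilyloxy)prop-1-en-2-yl]cyclopent-1-ene-1-carbaldehyde F2. Oxidation (H2O2, pyridine, CH2Cl2, 0 °C) gives the allylic selenoxide, whose suprafacial [2,3]-sigmatropic shift and selenenate hydrolysis should deliver the tertiary allylic alcohol on the same face, with the alkene in the ring. The route comes back at 12.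

**Step 15 (alkenylzinc addition).** The organometallic may add to the activated ring ketone, or Lewis-acidic zinc and zirconium species may open an oxirane, in competition with addition to the hindered aldehyde.
Fallback: the ring ketone is kept as its carbinol until the end. Setting out from 18:
- HF·pyridine should give the diol 2-hydroxy-4-(3-hydroxyprop-1-en-2-yl)-1-methyl-7-oxabicyclo[4.1.0]heptan-3-yl 3-methylbutanoate F3.
- Sharpless epoxidation as in step 13 should give the epoxy diol F4.
- TEMPO/PhI(OAc)2 should oxidise only the primary alcohol to the hydroxy aldehyde F5.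
- Addition of excess alkenylzinc 25 should give the silyl ether adduct F6, and citric acid/MeOH should then give the triol F7.
- Dess–Martin periodinane (excess) should oxidise both secondary carbinols at once, and the route comes back at 28.

## Further compounds

F1 | step 7 | cis-3-methyl-6-[3-(tert-butyldimethylsilyloxy)prop-1-en-2-yl]cyclohex-3-ene-1,2-diol (both OH trans to the side chain) | O[C@@H]1[C@H](O)C(C)=CC[C@H]1C(=C)CO[Si](C)(C)C(C)(C)C
F2 | step 6 | 2-methyl-3-(phenylselanyl)-5-[3-(tert-butyldimethylsilyloxy)prop-1-en-2-yl]cyclopent-1-ene-1-carbaldehyde (SePh trans to the side chain) | O=CC1=C(C)[C@H]([Se]c2ccccc2)C[C@H]1C(=C)CO[Si](C)(C)C(C)(C)C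
F3 | step 15 | 2-hydroxy-4-(3-hydroxyprop-1-en-2-yl)-1-methyl-7-oxabicyclo[4.1.0]heptan-3-yl 3-methylbutanoate | O[C@H]1[C@@]2(C)O[C@H]2C[C@@H](C(=C)CO)[C@@H]1OC(=O)CC(C)C
F4 | step 15 | 2-hydroxy-4-[(2S)-2-(hydroxymethyl)oxiran-2-yl]-1-methyl-7-oxabicyclo[4.1.0]heptan-3-yl 3-methylbutanoate | O[C@H]1[C@@]2(C)O[C@H]2C[C@@H]([C@]3(CO)CO3)[C@@H]1OC(=O)CC(C)C
F5 | step 15 | 4-[(2R)-2-formyloxiran-2-yl]-2-hydroxy-1-methyl-7-oxabicyclo[4.1.0]heptan-3-yl 3-methylbutanoate | O[C@H]1[C@@]2(C)O[C@H]2C[C@@H]([C@]3(C=O)CO3)[C@@H]1OC(=O)CC(C)C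
F6 | step 15 | 2-hydroxy-4-{(2R)-2-[(2E)-1-hydroxy-4-methyl-4-(trimethylsilyloxy)pent-2-en-1-yl]oxiran-2-yl}-1-methyl-7-oxabicyclo[4.1.0]heptan-3-yl 3-methylbutanoate | O[C@H]1[C@@]2(C)O[C@H]2C[C@@H]([C@]3(C(O)/C=C/C(C)(C)O[Si](C)(C)C)CO3)[C@@H]1OC(=O)CC(C)C
F7 | step 15 | 4-{(2R)-2-[(2E)-1,4-dihydroxy-4-methylpent-2-en-1-yl]oxiran-2-yl}-2-hydroxy-1-methyl-7-oxabicyclo[4.1.0]heptan-3-yl 3-methylbutanoate | O[C@H]1[C@@]2(C)O[C@H]2C[C@@H]([C@]3(C(O)/C=C/C(C)(C)O)CO3)[C@@H]1OC(=O)CC(C)C
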